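## Analysis of the target

The target (19) is an open-chain bis(bibenzyl): four benzene rings, called A to D here, joined in a row by a CH2CH2 bridge (A–B), a diaryl ether oxygen (B–C) and a second CH2CH2 bridge (C–D), with no ring besides the four arenes. Ring A is a 3-hydroxyphenyl group, ring B a para-phenylene with the bridge at C1 and the ether oxygen at C4, ring C a 1,2,4-trisubstituted phenol (bridge at C1, ether oxygen at C3, hydroxyl at C4), and ring D a catechol with the bridge at C1 and hydroxyls at C2 and C3. There is no stereocentre and no double bond, so the problem is one of regiochemistry and of handling four phenols. The sensitive groups are these phenols, above all the catechol of ring D, which is oxidised by air in base and by any oxidant applied to the rest of the molecule; rings A and D are also open to electrophilic halogenation. The hard bond is the diaryl ether: its oxygen must sit on C3 of ring C, next to a hydroxyl that ends up free, and it joins two halves of nearly equal size, so a conventional arylation would have to tell the two oxygens of ring C apart with protecting groups. The plan rests on one feature: the ether oxygen on C3 of ring C is ortho to the C4 hydroxyl, and the bridge at C1 is para to it. That is the pattern left when the oxygen of one 4-alkylphenol (ring B) bonds to an ortho carbon of a second, oxidised 4-alkylphenol (ring C), so both halves can be 4-(2-arylethyl)phenols and the ether is the last skeletal bond made.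

## Retrosynthetic reasoning

**19 to 18.** The last operation is cleavage of the three O–CH3 bonds on rings A and D. These phenols must stay masked throughout: a free catechol would be oxidised at the anode before any halophenol, and free phenols would quench the ylides. Methyl ethers survive base, the anode, zinc and hydrogenolysis, and they keep rings A and D harder to oxidise than a phenolate. The forward reaction must remove three methyl groups without touching the diaryl ether or the bridges.

**18 to 17.** Three C–H bonds (C3 and C5 of ring B, C5 of ring C) are traced back to two C–Cl bonds and one C–Br bond. These halogens are what the coupling leaves behind, and a single catalytic hydrogenolysis should remove all three. Nothing else in 17 is reducible under those conditions.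

**17 to 14 and 7.** The bond cut is the one between the ether oxygen and C3 of ring C. Cutting the other side of the oxygen (O to C4 of ring B) would call for an arylation of a ring C catechol monoether and for differentiated oxygens on ring C. Cutting here gives two phenols of the same type, 14 (rings C and D, two ortho bromines) and 7 (rings A and B, two ortho chlorines). The forward reaction oxidises 14 at an anode, lets the oxygen of 7 add to a bromine-bearing ortho carbon (dienone 15, then quinol ether 16), and rearomatises by reduction. The hydroxyl left free on ring C is the one that drove the oxidation, so it needs no protecting group. The halogens block every ortho carbon against C–C coupling, and the bromine/chlorine difference decides which phenol is oxidised.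

**7 to 2 and 3 (through 6, 5, 4).** The A–B bridge is cut between its two benzylic carbons as a C=C bond, made by Wittig olefination of aldehyde 4 with the ylide of salt 2. The halogenated ring is the aldehyde partner because 3 is bought with both chlorines in place, so no chlorination has to choose between a phenol ring and an anisole ring. The phenol of 3 is masked as an acetal ether (4), because its anion would consume the ylide and deactivate the carbonyl group. Alkene 5 is saturated by a metal-free hydrogen transfer to give 6, which leaves the C–Cl bonds alone, and acid then frees phenol 7. Salt 2 comes from bromide 1.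

**14 to 9 and 10 (through 13, 12, 11).** The C–D bridge is cut the same way: aldehyde 11 (from 10) and the ylide of salt 9 give alkene 12, which is reduced to 13 and unmasked to 14. The metal-free reduction matters more here, since C–Br bonds are lost readily under catalytic hydrogenation. Ring D is the ylide partner because alcohol 8 is converted into salt 9 in one step.

## Alternatives that were turned down

Alternative 1: Ring A is taken apart into a three-carbon bis-nucleophile, the bis(silyl) dienol ether A1 (1-methoxy-1,3-bis(trimethylsilyloxy)buta-1,3-diene), and a three-carbon bis-electrophile, the beta-ketoacetal A2 at the end of the ring B chain, which already carries rings B, C and D.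
- Forward key step: a Lewis-acid-promoted [3+3] cyclocondensation of A1 with A2 forms two C–C bonds and closes ring A as the methyl 6-(2-arylethyl)salicylate A3.
- For it: the hydroxyl of ring A ends up meta to the bridge by construction, the step echoes the polyketide origin of bibenzyl acids, and the cyclocondensation has no homo- versus cross-coupling question. On reliability of the key step it is stronger than the chosen route.
- Against it: ring A is the simplest ring of the molecule and is bought ready-made as a 3-methoxybenzyl unit. A2 must be built on a fragment that already contains the diaryl ether, so the hard bond is pushed back to an earlier, unspecified arylation. A3 carries an ester that costs a saponification and a decarboxylation before the final deprotection.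
- Comparison: the chosen route spends its one risky step on the ether itself, reaches it from two halves made by the same four operations, and is shorter.

Alternative 2: The bond from the C–D bridge to C1 of ring D and the neighbouring C2–O bond of ring D are cut together.
- Forward key step: 3-fluoroanisole A4 is lithiated between fluorine and methoxy and loses fluoride to give 3-methoxybenzyne A5. The 2-arylethyllithium A6, which carries rings A, B and C, adds at the aryne carbon meta to methoxy. The resulting aryllithium is trapped with a borate and oxidised to the phenol A7.
- For it: two adjacent bonds form in one pot, the methoxy group directs the addition, and no halogen ballast or redox detour is needed. On atom economy it is stronger than the chosen route.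
- Against it: the 2,3-dioxygenated benzyl unit of ring D is an inexpensive purchased building block. A6 is a primary alkyllithium that must be generated on an advanced fragment with a diaryl ether and four benzylic positions, and must coexist with the aryne precursor A4; addition of the product aryllithium to more A5 and proton transfers compete. The free inner hydroxyl of A7 is a differentiation the target does not need. The diaryl ether again has to exist before the key step.
- Comparison: the chosen route keeps organolithium chemistry off advanced material, builds both bridges from aldehydes by the same Wittig and reduction pair, and addresses the ether directly.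

Alternative 3: Ring B is taken apart into methyl coumalate A8 and the ethynyl ether A9 of the ring C phenol.
- Forward key step: an inverse-demand [4+2] cycloaddition of A8 with A9 followed by decarboxylative cycloreversion forms two C–C bonds and closes ring B as the methyl 4-aryloxybenzoate A10.
- For it: the ether C–O bond is already present in A9, the para relation follows from the polarisation of both partners, and no homo-coupling is possible. On regiochemical certainty of the ether it is stronger than the chosen route.
- Against it: A9 needs the ring C phenol A11, whose two oxygens are already differentiated, and then two further steps to a sensitive ynol ether. The ester of A10 must still be turned into the A–B bridge (reduction, olefination, saturation). A10 itself is reachable in one step by nucleophilic aromatic substitution of A11 on methyl 4-fluorobenzoate A12, so building ring B from scratch buys little.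
- Comparison: the chosen route joins two complete bibenzyls in one event and needs no differentiation of the ring C oxygens.

Key step: step 11

Remark on the chemistry: the target has no stereocentre. Alkenes 5 and 12 are expected as E/Z mixtures and are reduced as such, so their SMILES carry no double-bond descriptor. Dienones 15 and 16 are racemic and their sp3 centres vanish on rearomatisation.

## Route

Step 1
Reactants: 1 3-methoxybenzyl bromide
Product: 2 (3-methoxybenzyl)triphenylphosphonium bromide
Conditions: PPh3, toluene, reflux
Reagents that add atoms: triphenylphosphine, c1ccc(cc1)P(c1ccccc1)c1ccccc1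
Why: SN2 quaternisation of the phosphine by a primary benzylic bromide; the salt should crystallise from toluene and need no chromatography.

Step 2
Reactants: 3 3,5-dichloro-4-hydroxybenzaldehyde
Product: 4 3,5-dichloro-4-(methoxymethoxy)benzaldehyde
Conditions: MOMCl, iPr2NEt, CH2Cl2, 0 °C to rt
Reagents that add atoms: chloromethyl methyl ether, COCCl
Why: O-alkylation of an acidic phenol (Williamson type); it masks the phenol, whose anion would otherwise quench the ylide and turn the aldehyde into an unreactive vinylogous carboxylate.

Step 3
Reactants: 2 (3-methoxybenzyl)triphenylphosphonium bromide; 4 3,5-dichloro-4-(methoxymethoxy)benzaldehyde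
Product: 5 1,3-dichloro-2-(methoxymethoxy)-5-[2-(3-methoxyphenyl)ethenyl]benzene (E/Z mixture)
Conditions: KOtBu, THF, 0 °C to rt
Reagents that add atoms: none
Why: Wittig olefination with a semi-stabilised benzylic ylide; the E/Z ratio does not matter because the double bond is saturated next, and an alkoxide base in place of an alkyllithium avoids halogen–metal exchange.

Step 4
Reactants: 5 1,3-dichloro-2-(methoxymethoxy)-5-[2-(3-methoxyphenyl)ethenyl]benzene
Product: 6 1,3-dichloro-2-(methoxymethoxy)-5-[2-(3-methoxyphenyl)ethyl]benzene
Conditions: TsNHNH2, NaOAc, DME–H2O, reflux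
Reagents that add atoms: none
Why: Diimide reduction; HN=NH released from the sulfonyl hydrazide transfers H2 to the C=C bond in a concerted, metal-free step, so the aryl C–Cl bonds and the acetal are not touched.

Step 5
Reactants: 6 1,3-dichloro-2-(methoxymethoxy)-5-[2-(3-methoxyphenyl)ethyl]benzene
Product: 7 2,6-dichloro-4-[2-(3-methoxyphenyl)ethyl]phenol
Conditions: conc. HCl (cat.), MeOH, 50 °C
Reagents that add atoms: none
Why: Acid-catalysed acetal exchange transfers the methoxymethyl group to methanol; the dichlorophenol is a good leaving group and the aryl methyl ether is inert.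

Step 6
Reactants: 8 2,3-dimethoxybenzyl alcohol
Product: 9 (2,3-dimethoxybenzyl)triphenylphosphonium bromide
Conditions: PPh3·HBr, MeCN, reflux
Reagents that add atoms: triphenylphosphonium bromide (triphenylphosphine hydrobromide), [Br-].[PH+](c1ccccc1)(c1ccccc1)c1ccccc1
Why: Direct conversion of an electron-rich benzylic alcohol into its phosphonium salt; protonation and loss of water give a benzylic electrophile stabilised by the ortho methoxy group, which the phosphine captures, so one step replaces bromination plus quaternisation.

Step 7
Reactants: 10 3,5-dibromo-4-hydroxybenzaldehyde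
Product: 11 3,5-dibromo-4-(methoxymethoxy)benzaldehyde
Conditions: MOMCl, iPr2NEt, CH2Cl2, 0 °C to rt
Reagents that add atoms: chloromethyl methyl ether, COCCl
Why: The same O-alkylation as in step 2, for the same reason.

Step 8
Reactants: 9 (2,3-dimethoxybenzyl)triphenylphosphonium bromide; 11 3,5-dibromo-4-(methoxymethoxy)benzaldehyde
Product: 12 1,3-dibromo-5-[2-(2,3-dimethoxyphenyl)ethenyl]-2-(methoxymethoxy)benzene (E/Z mixture)
Conditions: KOtBu, THF, 0 °C to rt
Reagents that add atoms: none
Why: Wittig olefination as in step 3; the alkoxide base leaves the aryl bromides alone, and both alkene isomers converge in the next step.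

Step 9
Reactants: 12 1,3-dibromo-5-[2-(2,3-dimethoxyphenyl)ethenyl]-2-(methoxymethoxy)benzene
Product: 13 1,3-dibromo-5-[2-(2,3-dimethoxyphenyl)ethyl]-2-(methoxymethoxy)benzene
Conditions: TsNHNH2, NaOAc, DME–H2O, reflux
Reagents that add atoms: none
Why: Diimide reduction as in step 4; the metal-free hydrogen transfer is chosen because aryl C–Br bonds would be cleaved under hydrogenation over Pd.

Step 10
Reactants: 13 1,3-dibromo-5-[2-(2,3-dimethoxyphenyl)ethyl]-2-(methoxymethoxy)benzene
Product: 14 2,6-dibromo-4-[2-(2,3-dimethoxyphenyl)ethyl]phenol
Conditions: conc. HCl (cat.), MeOH, 50 °C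
Reagents that add atoms: none
Why: Acid-catalysed acetal exchange as in step 5; the two aryl methyl ethers of ring D are stable to dilute acid.

Step 11
Reactants: 14 2,6-dibromo-4-[2-(2,3-dimethoxyphenyl)ethyl]phenol; 7 2,6-dichloro-4-[2-(3-methoxyphenyl)ethyl]phenol
Product: 17 2-bromo-6-{2,6-dichloro-4-[2-(3-methoxyphenyl)ethyl]phenoxy}-4-[2-(2,3-dimethoxyphenyl)ethyl]phenol, via ortho-aryloxy bromodienone 15 (not isolated), via para-methoxy quinol ether 16 (not isolated)
Conditions: 7 (3 equiv), LiClO4 (0.1 M), 2,6-lutidine, MeOH, glassy-carbon anode, Pt cathode, undivided cell, potential held at the first anodic wave of 14 (located beforehand by cyclic voltammetry of 14 and 7 in the cell medium), 0 °C, ca. 2 F/mol of 14; then Zn dust, AcOH, rt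
Reagents that add atoms: none
Why: This is an anodic oxidative phenol C–O coupling followed by reductive rearomatisation, the known way from ortho,ortho-dihalophenols to ortho-aryloxyphenols, applied here to two different phenols. Partial ionisation by 2,6-lutidine lets 14 give up two electrons at a potential well below that of the anisole ring A and the veratrole ring D, and the resulting phenoxenium-type ion carries its chain at C4 and a bromine on each ortho carbon. The oxygen of 7, present in excess, adds to one bromine-bearing ortho carbon to give dienone 15; in methanol this should lose bromide and take up solvent at C4 to give quinol ether 16, a form that cannot be oxidised further. Zinc in acetic acid then expels methoxide (or bromide from any surviving 15) by two-electron reduction and restores the phenol of ring C, now with the ether oxygen ortho to its hydroxyl. No ring is closed, and the sp3 centres of 15 and 16 are racemic and disappear on rearomatisation. Three selectivities are needed: C–O over C–C coupling, secured because every ortho carbon of both phenols carries a halogen and both para carbons carry the chains; oxidation of 14 in preference to 7, which rests on the lower potential expected for a dibromophenol than for a dichlorophenol and on holding the anode at the first wave; and capture of oxidised 14 by 7 and not by a second molecule of 14, which the excess of 7 favours. Capture of the cation by methanol at C4 is harmless, since zinc returns that quinol ether to 14.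

Step 12
Reactants: 17 2-bromo-6-{2,6-dichloro-4-[2-(3-methoxyphenyl)ethyl]phenoxy}-4-[2-(2,3-dimethoxyphenyl)ethyl]phenol
Product: 18 4-[2-(2,3-dimethoxyphenyl)ethyl]-2-{4-[2-(3-methoxyphenyl)ethyl]phenoxy}phenol
Conditions: H2, 10% Pd/C, Et3N, MeOH–EtOAc, rt
Reagents that add atoms: none
Why: Heterogeneous catalytic hydrogenolysis of the aryl C–Br and C–Cl bonds; Et3N takes up the hydrogen halide so the Pd surface stays active, and the methyl ethers, the diaryl ether and the bridges are inert.

Step 13
Reactants: 18 4-[2-(2,3-dimethoxyphenyl)ethyl]-2-{4-[2-(3-methoxyphenyl)ethyl]phenoxy}phenol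
Product: 19 3-[2-(4-hydroxy-3-{4-[2-(3-hydroxyphenyl)ethyl]phenoxy}phenyl)ethyl]benzene-1,2-diol
Conditions: BBr3, CH2Cl2, −78 °C to rt; then H2O, 0 °C, under argon
Reagents that add atoms: none
Why: Lewis-acid cleavage of aryl methyl ethers; BBr3 coordinates each methoxy oxygen and bromide attacks the methyl carbon (SN2), while the diaryl ether has no sp3 carbon on oxygen and survives, and aqueous work-up frees the four phenols.

## Compound list

1 | 3-methoxybenzyl bromide | COc1cccc(CBr)c1 | starting material
2 | (3-methoxybenzyl)triphenylphosphonium bromide | COc1cccc(C[P+](c2ccccc2)(c2ccccc2)c2ccccc2)c1.[Br-] | intermediate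
3 | 3,5-dichloro-4-hydroxybenzaldehyde | O=Cc1cc(Cl)c(O)c(Cl)c1 | starting material
4 | 3,5-dichloro-4-(methoxymethoxy)benzaldehyde | COCOc1c(Cl)cc(C=O)cc1Cl | intermediate
5 | 1,3-dichloro-2-(methoxymethoxy)-5-[2-(3-methoxyphenyl)ethenyl]benzene (E/Z mixture) | COCOc1c(Cl)cc(C=Cc2cccc(OC)c2)cc1Cl | intermediate
6 | 1,3-dichloro-2-(methoxymethoxy)-5-[2-(3-methoxyphenyl)ethyl]benzene | COCOc1c(Cl)cc(CCc2cccc(OC)c2)cc1Cl | intermediate
7 | 2,6-dichloro-4-[2-(3-methoxyphenyl)ethyl]phenol | COc1cccc(CCc2cc(Cl)c(O)c(Cl)c2)c1 | intermediate
8 | 2,3-dimethoxybenzyl alcohol | COc1cccc(CO)c1OC | starting material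
9 | (2,3-dimethoxybenzyl)triphenylphosphonium bromide | COc1cccc(C[P+](c2ccccc2)(c2ccccc2)c2ccccc2)c1OC.[Br-] | intermediate
10 | 3,5-dibromo-4-hydroxybenzaldehyde | O=Cc1cc(Br)c(O)c(Br)c1 | starting material
11 | 3,5-dibromo-4-(methoxymethoxy)benzaldehyde | COCOc1c(Br)cc(C=O)cc1Br | intermediate
12 | 1,3-dibromo-5-[2-(2,3-dimethoxyphenyl)ethenyl]-2-(methoxymethoxy)benzene (E/Z mixture) | COCOc1c(Br)cc(C=Cc2cccc(OC)c2OC)cc1Br | intermediate
13 | 1,3-dibromo-5-[2-(2,3-dimethoxyphenyl)ethyl]-2-(methoxymethoxy)benzene | COCOc1c(Br)cc(CCc2cccc(OC)c2OC)cc1Br | intermediate
14 | 2,6-dibromo-4-[2-(2,3-dimethoxyphenyl)ethyl]phenol | COc1cccc(CCc2cc(Br)c(O)c(Br)c2)c1OC | intermediate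
15 | 2,6-dibromo-6-{2,6-dichloro-4-[2-(3-methoxyphenyl)ethyl]phenoxy}-4-[2-(2,3-dimethoxyphenyl)ethyl]cyclohexa-2,4-dien-1-one (racemic, not isolated) | O=C1C(Br)=CC(CCc2cccc(OC)c2OC)=CC1(Br)Oc1c(Cl)cc(CCc2cccc(OC)c2)cc1Cl | intermediate
16 | 2-bromo-6-{2,6-dichloro-4-[2-(3-methoxyphenyl)ethyl]phenoxy}-4-[2-(2,3-dimethoxyphenyl)ethyl]-4-methoxycyclohexa-2,5-dien-1-one (racemic, not isolated) | O=C1C(Br)=CC(OC)(CCc2cccc(OC)c2OC)C=C1Oc1c(Cl)cc(CCc2cccc(OC)c2)cc1Cl | intermediate
17 | 2-bromo-6-{2,6-dichloro-4-[2-(3-methoxyphenyl)ethyl]phenoxy}-4-[2-(2,3-dimethoxyphenyl)ethyl]phenol | COc1cccc(CCc2cc(Cl)c(Oc3cc(CCc4cccc(OC)c4OC)cc(Br)c3O)c(Cl)c2)c1 | intermediate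
18 | 4-[2-(2,3-dimethoxyphenyl)ethyl]-2-{4-[2-(3-methoxyphenyl)ethyl]phenoxy}phenol | COc1cccc(CCc2ccc(Oc3cc(CCc4cccc(OC)c4OC)ccc3O)cc2)c1 | intermediate
19 | 3-[2-(4-hydroxy-3-{4-[2-(3-hydroxyphenyl)ethyl]phenoxy}phenyl)ethyl]benzene-1,2-diol | Oc1cccc(CCc2ccc(Oc3cc(CCc4cccc(O)c4O)ccc3O)cc2)c1 | target

## Step count and risk

Total step count: 13. Longest linear sequence: 7 steps (steps 6, 8, 9, 10, 11, 12 and 13 from 8; the chloro half through steps 1, 3, 4, 5 is equally long).

**Step 11 (key step).** The likely failure is loss of direction in the coupling.
- The oxidation potentials of 14 and 7 are expected to differ only slightly, so the anode may oxidise 7 as well. Oxidised 7 captured by 14 would carry through steps 12 and 13 to a constitutional isomer of the target, and oxidised 14 captured by a second molecule of 14 gives the homo-dimer.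
- If the potential drifts upward, the bromide released on the way to 16 could be oxidised and brominate ring D.
- Fallback: a copper-catalysed Ullmann ether synthesis, which sets out from 14 and 7 and returns at 18. Phenol 14 would be benzylated (BnBr, K2CO3, DMF) to 2-(benzyloxy)-1,3-dibromo-5-[2-(2,3-dimethoxyphenyl)ethyl]benzene F1. Phenol 7 would be dechlorinated (H2, Pd/C, Et3N, MeOH) to 4-[2-(3-methoxyphenyl)ethyl]phenol F2. F2 would then be coupled with an excess of F1 (CuI, picolinic acid, K3PO4, DMSO, 90 °C) to 2-(benzyloxy)-1-bromo-5-[2-(2,3-dimethoxyphenyl)ethyl]-3-{4-[2-(3-methoxyphenyl)ethyl]phenoxy}benzene F3; the excess of F1 limits double arylation. Hydrogenolysis of F3 (H2, Pd/C, Et3N) should remove the benzyl group and the remaining bromine together and give 18.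

**Step 12.** The likely failure is incomplete hydrodechlorination. The two chlorines flank the ether oxygen on ring B and are the slowest C–X bonds to cleave, and the halide salts formed slow the catalyst further, so mono- and dichloro products could remain.
- Fallback: reverse the order of the last two operations, setting out from 17 and returning at 19. BBr3 in CH2Cl2 would first cleave the three methyl ethers of 17 to 3-[2-(3-bromo-5-{2,6-dichloro-4-[2-(3-hydroxyphenyl)ethyl]phenoxy}-4-hydroxyphenyl)ethyl]benzene-1,2-diol F4. F4 dissolves in degassed aqueous NaOH as its phenolate and would be dehalogenated there with Ni–Al alloy, a classical reduction of halophenols in alkali, to give 19 after acidification under argon.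

**Step 9 (step 4 is the same reaction on the chloro series).** The likely failure is incomplete saturation. Diimide disproportionates faster than it reduces a conjugated 1,2-diarylalkene, so some 12 may remain, and it would be hard to separate from 13.
- Fallback: build the bridge without halogens and brominate last, setting out from 9 and returning at 14. Salt 9 would be condensed with purchased 4-(benzyloxy)benzaldehyde (KOtBu, THF) to 1-[2-(4-(benzyloxy)phenyl)ethenyl]-2,3-dimethoxybenzene F5. Hydrogenation over Pd/C would saturate the alkene and remove the benzyl group to give 4-[2-(2,3-dimethoxyphenyl)ethyl]phenol F6. Amine-catalysed ortho-bromination (NBS, 2 equiv, cat. iPr2NH, CH2Cl2, 0 °C) should then place both bromines next to the hydroxyl, the para position being blocked, and give 14. The price is a bromination that must prefer the phenol ring over ring D.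

**Step 13.** The likely failures are oxidative degradation of the free catechol of ring D during aqueous work-up and chromatography of the polar tetraphenol, and partial cleavage that leaves a monomethyl catechol.
- Fallback: a different cleavage with capture as a stable derivative, setting out from 18 and returning at 19. Compound 18 would be demethylated in molten pyridinium chloride at about 190 °C under argon (Brønsted acid activation, chloride as nucleophile). The crude product would be acetylated directly (Ac2O, pyridine) to the tetraacetate 3-[2-(4-acetoxy-3-{4-[2-(3-acetoxyphenyl)ethyl]phenoxy}phenyl)ethyl]-1,2-phenylene diacetate F7, which is not air-sensitive and can be purified. Acid methanolysis (HCl, MeOH, argon) would then release 19.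

## Further compounds

F1 | step 11 | 2-(benzyloxy)-1,3-dibromo-5-[2-(2,3-dimethoxyphenyl)ethyl]benzene | COc1cccc(CCc2cc(Br)c(OCc3ccccc3)c(Br)c2)c1OC
F2 | step 11 | 4-[2-(3-methoxyphenyl)ethyl]phenol | COc1cccc(CCc2ccc(O)cc2)c1
F3 | step 11 | 2-(benzyloxy)-1-bromo-5-[2-(2,3-dimethoxyphenyl)ethyl]-3-{4-[2-(3-methoxyphenyl)ethyl]phenoxy}benzene | COc1cccc(CCc2ccc(Oc3cc(CCc4cccc(OC)c4OC)cc(Br)c3OCc5ccccc5)cc2)c1
F4 | step 12 | 3-[2-(3-bromo-5-{2,6-dichloro-4-[2-(3-hydroxyphenyl)ethyl]phenoxy}-4-hydroxyphenyl)ethyl]benzene-1,2-diol | Oc1cccc(CCc2cc(Cl)c(Oc3cc(CCc4cccc(O)c4O)cc(Br)c3O)c(Cl)c2)c1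
F5 | step 9 | 1-[2-(4-(benzyloxy)phenyl)ethenyl]-2,3-dimethoxybenzene (E/Z mixture) | COc1cccc(C=Cc2ccc(OCc3ccccc3)cc2)c1OC
F6 | step 9 | 4-[2-(2,3-dimethoxyphenyl)ethyl]phenol | COc1cccc(CCc2ccc(O)cc2)c1OC
F7 | step 13 | 3-[2-(4-acetoxy-3-{4-[2-(3-acetoxyphenyl)ethyl]phenoxy}phenyl)ethyl]-1,2-phenylene diacetate | CC(=O)Oc1cccc(CCc2ccc(Oc3cc(CCc4cccc(OC(C)=O)c4OC(C)=O)ccc3OC(C)=O)cc2)c1
A1 | alternative 1 | 1-methoxy-1,3-bis(trimethylsilyloxy)buta-1,3-diene | COC(O[Si](C)(C)C)=CC(=C)O[Si](C)(C)C
A2 | alternative 1 | 5-(4-{5-[2-(2,3-dimethoxyphenyl)ethyl]-2-methoxyphenoxy}phenyl)-1,1-dimethoxypentan-3-one | COC(OC)CC(=O)CCc1ccc(Oc2cc(CCc3cccc(OC)c3OC)ccc2OC)cc1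
A3 | alternative 1 | methyl 2-hydroxy-6-[2-(4-{5-[2-(2,3-dimethoxyphenyl)ethyl]-2-methoxyphenoxy}phenyl)ethyl]benzoate | COC(=O)c1c(O)cccc1CCc1ccc(Oc2cc(CCc3cccc(OC)c3OC)ccc2OC)cc1
A4 | alternative 2 | 3-fluoroanisole | COc1cccc(F)c1
A5 | alternative 2 | 3-methoxybenzyne (1,2-didehydro-3-methoxybenzene) | COC1=CC=CC#C1
A6 | alternative 2 | 2-(4-methoxy-3-{4-[2-(3-methoxyphenyl)ethyl]phenoxy}phenyl)ethyllithium | [Li]CCc1ccc(OC)c(Oc2ccc(CCc3cccc(OC)c3)cc2)c1
A7 | alternative 2 | 2-methoxy-6-[2-(4-methoxy-3-{4-[2-(3-methoxyphenyl)ethyl]phenoxy}phenyl)ethyl]phenol | COc1cccc(CCc2ccc(Oc3cc(CCc4cccc(OC)c4O)ccc3OC)cc2)c1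
A8 | alternative 3 | methyl coumalate (methyl 2-oxo-2H-pyran-5-carboxylate) | COC(=O)C1=COC(=O)C=C1
A9 | alternative 3 | 4-[2-(2,3-dimethoxyphenyl)ethyl]-2-(ethynyloxy)-1-methoxybenzene | C#COc1cc(CCc2cccc(OC)c2OC)ccc1OC
A10 | alternative 3 | methyl 4-{5-[2-(2,3-dimethoxyphenyl)ethyl]-2-methoxyphenoxy}benzoate | COC(=O)c1ccc(Oc2cc(CCc3cccc(OC)c3OC)ccc2OC)cc1
A11 | alternative 3 | 5-[2-(2,3-dimethoxyphenyl)ethyl]-2-methoxyphenol | COc1ccc(CCc2cccc(OC)c2OC)cc1O
A12 | alternative 3 | methyl 4-fluorobenzoate | COC(=O)c1ccc(F)cc1
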